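**Two logarithms.** A ratio of two logarithms carries this flask. A racemate of left-handed and right-handed substrate stands with single-handed free catalyst, and partner dissolves from gas. What matters is the excess of right-handed substrate among what is left of the two.

| flask | left-handed substrate | right-handed substrate | gas | free catalyst | remark | time |
|---|---|---|---|---|---|---|
| Thursday's | 1.5 M | 1.5 M | 44 mM (held) | 32 mM | run made earlier |  |
| flask | 1.0 M | 1.0 M | 44 mM (held) | 32 mM |  | 4.0 h |

Thursday's run (percent of the left-handed substrate and right-handed substrate together charged)

| time / min | right-handed substrate / % | left-handed substrate / % |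
|---|---|---|
| 6.00 | 49.8 | 42.4 |
| 15.0 | 49.9 | 31.0 |
| 20.0 | 49.2 | 25.7 |
| 30.0 | 49.1 | 17.0 |
| 40.0 | 49.0 | 10.3 |
| 50.0 | 48.7 | 6.1 |

(each reading ± 0.3 percentage points)

1. whether the excess of right-handed substrate over left-handed substrate among what is left of the two reaches 80 % by 4.0 h (yes / no)
2. the highest excess of right-handed substrate over left-handed substrate among what is left of the two up to 4.0 h

**Thursday's factor.** At 50.0 min, Thursday's run reads left-handed substrate 6.1 % and right-handed substrate 48.7 %, from a half each. The logarithm of the left-handed fraction left, over that of the right-handed fraction left, reads 79.9. This is the selectivity factor s. Thursday's right-handed loss is 1.3 percentage points against a scatter of 0.3 points, so s is a rough reading.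

**The charge.** The charge falls from 1.5 M to 1.0 M of each substrate. By hand, s stays: on the proposed steps, both substrates meet the same c(partner) and c(free catalyst), which cancel from the ratio. With f the right-handed fraction left, the left-handed fraction is f^s. So this flask reaches 80 % with right-handed substrate at 48.6 % of the total charged.

**Catalyst and gas.** Free catalyst at 32 mM and gas at 44 mM stay as on Thursday. By hand, both enter the clock and cancel from s.

**The time.** The flask has 4.80 times Thursday's last reading time, and Thursday's excess then read 77.7 %. This reckoning therefore says yes, with the excess close to its ceiling.

**The forecast.** The forecast gives yes and 99.8 %, within 98 % to 100 %, and reads from Thursday's run: “so selectivity is about 75”.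

**The flask.** The flask gives yes and >99.9 %.

    free catalyst → spent catalyst (k = 2.40 × 10⁻⁶ s⁻¹)
    2 partner → homo dimer (k = 0.00650 M⁻¹ s⁻¹)
    partner + free catalyst + left-handed substrate → free catalyst + left-handed product (k = 0.790 M⁻² s⁻¹)
    partner + free catalyst + right-handed substrate → free catalyst + right-handed product (k = 0.0120 M⁻² s⁻¹)
    gas ⇌ partner, rate k5*(csat - [partner]) (kL = 0.0290 s⁻¹)

In this flask the excess passes 80 % at 0.777 h, with right-handed substrate at 48.3 %, where s had put it at 48.6 %. At 4.00 h, 80 % of the right-handed charge stands in this flask, so f^s gives a left-handed fraction of 2.58 × 10⁻⁸, and the flask holds 0 % of the left-handed charge. In the run with half the right-handed substrate, f^s is taken with the same s, and that flask ends at an excess of >99.9 %.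

The runs were generated by integration for substances that don't exist.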